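## Retrosynthetic overview

1. Target 18 ⇐ 16 ⇐ 13: the ester and silyl groups come off last; the angelate is put on the free 3-OH of bicyclic hydroxy ester 13.
2. 13 ⇐ epoxy-polyene 11 by a titanocene radical cascade: ring A closes first, then ring B, and termination gives the 8(17)-methylene. C3 comes from the epoxide; C4, C5, C9 and C10 come from the chair–chair folding.
3. 11 ⇐ tert-butyl geranylgeranoate 8 by terminal allylic oxidation and Sharpless epoxidation.
4. Key disconnection C12–C13: 8 ⇐ homofarnesyl bromide 4 (electrophilic C12) + (E)-β-stannyl crotonate 7. Stannane 7 is a β-acylvinyl anion (d3, homoenolate-type) equivalent, so the normally electrophilic enoate β-carbon is the nucleophile and the 13E geometry is fixed in the coupling.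
5. 4 ⇐ farnesyl bromide 1 plus one carbon; 7 ⇐ but-2-ynoic acid 5.

Assumption: the SMILES is read as the ent-labdane (3R,4S,5S,9R,10S) with 13E acid, Z (angelate) ester and the C4 CH2OH equatorial (C18, trans to C20); 1, 5 and angelic acid 14 are taken as commercial.

## Route

Step 1
Reactants: 1 (2E,6E)-farnesyl bromide
Product: 3 (3E,7E)-homofarnesol, via isopropoxydimethyl(homofarnesyl)silane 2 (not isolated)
Conditions: ClCH2SiMe2(OiPr), Mg, THF, rt; then 1, CuI (5 mol %), 0 °C to rt; then 30% H2O2, KF, KHCO3, THF/MeOH, rt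
Reagents that add atoms: (chloromethyl)isopropoxydimethylsilane, ClC[Si](C)(C)OC(C)C; hydrogen peroxide, OO
Why: SN2 coupling of Tamao's silylmethyl Grignard reagent (a hydroxymethyl anion equivalent) at the unhindered C1 of the allylic bromide, then Tamao–Fleming oxidation of the C–Si bond, gives the one-carbon homologue with both E alkenes untouched.

Step 2
Reactants: 3 (3E,7E)-homofarnesol
Product: 4 (3E,7E)-homofarnesyl bromide
Conditions: CBr4, PPh3, DCM, 0 °C
Reagents that add atoms: carbon tetrabromide, BrC(Br)(Br)Br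
Why: Appel bromination converts the primary homoallylic alcohol to the bromide under neutral conditions without touching the alkenes.

Step 3
Reactants: 5 but-2-ynoic acid
Product: 6 tert-butyl but-2-ynoate
Conditions: 2-methylpropene, H2SO4 (cat.), DCM, sealed vessel, rt
Reagents that add atoms: 2-methylpropene, C=C(C)C
Why: Acid-catalysed addition of the acid to isobutene gives the tert-butyl ester, which survives fluoride, base and the radical step and can be removed at the end without base.

Step 4
Reactants: 6 tert-butyl but-2-ynoate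
Product: 7 tert-butyl (E)-3-(tributylstannyl)but-2-enoate
Conditions: Bu3SnH, LiN(iPr)2, THF, 0 °C; CuBr·SMe2, −78 °C; then 6, MeOH, −78 °C
Reagents that add atoms: tributyltin hydride, CCCC[SnH](CCCC)CCCC
Why: Kinetic syn-stannylcupration of the ynoate at −78 °C with in situ protonation (Piers conditions) places tin on the β-carbon trans to the ester, giving the configurationally defined E stannane.

Step 5
Reactants: 4 (3E,7E)-homofarnesyl bromide; 7 tert-butyl (E)-3-(tributylstannyl)but-2-enoate
Product: 8 tert-butyl (2E,6E,10E)-geranylgeranoate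
Conditions: [(η3-C3H5)PdCl]2 (2.5 mol %), P(t-Bu)2Me (15 mol %), Me4NF, 3 Å MS, THF, rt
Reagents that add atoms: none
Why: Alkyl–alkenyl Stille coupling under Fu conditions (known for simple alkenylstannanes with primary alkyl bromides; the β-stannyl enoate is an untested but mechanistically ordinary partner) joins electrophilic C12 to the normally electrophilic enoate β-carbon C13 with retention of the stannane geometry, so the 13E alkene is set directly.

Step 6
Reactants: 8 tert-butyl (2E,6E,10E)-geranylgeranoate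
Product: 9 tert-butyl (2E,6E,10E,14E)-16-hydroxygeranylgeranoate
Conditions: SeO2 (0.3 equiv), salicylic acid (0.1 equiv), t-BuOOH, DCM, 0 °C to rt, stopped at partial conversion
Reagents that add atoms: tert-butyl hydroperoxide, CC(C)(C)OO
Why: Catalytic SeO2 allylic oxidation (ene reaction then [2,3]-shift) selects the E-methyl of the terminal, most electron-rich trisubstituted alkene, the conjugated 2,3-alkene being inert.

Step 7
Reactants: 9 tert-butyl (2E,6E,10E,14E)-16-hydroxygeranylgeranoate
Product: 11 tert-butyl (2E,6E,10E)-13-[(2R,3R)-3-{[(tert-butyldimethylsilyl)oxy]methyl}-3-methyloxiran-2-yl]-3,7,11-trimethyltrideca-2,6,10-trienoate, via epoxy alcohol 10 (not isolated)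
Conditions: Ti(OiPr)4 (10 mol %), D-(−)-diethyl tartrate (12 mol %), t-BuOOH, 4 Å MS, DCM, −20 °C; then TBSCl, imidazole, 0 °C to rt
Reagents that add atoms: tert-butyl hydroperoxide, CC(C)(C)OO; tert-butyldimethylsilyl chloride, CC(C)(C)[Si](C)(C)Cl
Why: Sharpless asymmetric epoxidation with the D-(−)-tartrate gives the (R,R)-epoxide of the E allylic alcohol under reagent control (the L-(+)-tartrate gives the S,S series), the other alkenes being inert, and in situ silylation caps the primary alcohol.

Step 8
Reactants: 11 epoxy silyl ether (name as in step 7)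
Product: 13 tert-butyl (13E)-(3R,4S,5S,9R,10S)-18-[(tert-butyldimethylsilyl)oxy]-3-hydroxylabda-8(17),13-dien-15-oate, via 3-O-trimethylsilyl ether 12 (not isolated)
Conditions: Cp2TiCl2 (20 mol %), Mn, Me3SiCl, 2,4,6-collidine, THF, rt; then K2CO3, MeOH
Reagents that add atoms: none
Why: Cp2TiCl opens the epoxide at the tertiary carbon (Nugent–RajanBabu) to a C4 radical that closes ring A then ring B by two 6-endo cyclisations through a chair–chair array (C3–O and the larger CH2OTBS group equatorial, E alkenes giving the trans fusion and equatorial C9 chain), and the tertiary C8 radical is trapped by trivalent titanium and loses hydride to the exocyclic alkene, the electron-poor enoate being too slow an acceptor to compete.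

Step 9
Reactants: 13 bicyclic hydroxy ester (name as in step 8); 14 angelic acid
Product: 16 tert-butyl (13E)-(3R,4S,5S,9R,10S)-3-[(Z)-2-methylbut-2-enoyloxy]-18-[(tert-butyldimethylsilyl)oxy]labda-8(17),13-dien-15-oate, via angelic 2,4,6-trichlorobenzoic anhydride 15 (not isolated)
Conditions: 14, 2,4,6-trichlorobenzoyl chloride, Et3N, toluene, rt; then 13, 75 °C
Reagents that add atoms: none
Why: Yamaguchi esterification through the mixed anhydride acylates the hindered equatorial alcohol in hot toluene without a nucleophilic catalyst, conditions known to keep the Z (angelate) geometry.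

Step 10
Reactants: 16 angelate (name as in step 9)
Product: 18 (13E)-(3R,4S,5S,9R,10S)-3-[(Z)-2-methylbut-2-enoyloxy]-18-hydroxylabda-8(17),13-dien-15-oic acid, via trimethylsilyl ester 17 (not isolated)
Conditions: Me3SiOTf, 2,6-lutidine, DCM, 0 °C; then HF·pyridine, THF, 0 °C to rt
Reagents that add atoms: none
Why: Silyl triflate with a hindered base converts the tert-butyl ester to a silyl ester with loss of isobutene, and HF·pyridine then cleaves the silyl ester and the TBS ether under mildly acidic, non-nucleophilic conditions that spare the angelate and the exocyclic alkene and avoid 3-O to 18-O acyl migration.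

## Compound list

1 | (2E,6E)-farnesyl bromide, (2E,6E)-1-bromo-3,7,11-trimethyldodeca-2,6,10-triene | CC(C)=CCC/C(C)=C/CC/C(C)=C/CBr | starting material
2 | isopropoxydimethyl[(3E,7E)-4,8,12-trimethyltrideca-3,7,11-trien-1-yl]silane | CC(C)=CCC/C(C)=C/CC/C(C)=C/CC[Si](C)(C)OC(C)C | intermediate
3 | (3E,7E)-homofarnesol, (3E,7E)-4,8,12-trimethyltrideca-3,7,11-trien-1-ol | CC(C)=CCC/C(C)=C/CC/C(C)=C/CCO | intermediate
4 | (3E,7E)-homofarnesyl bromide, (6E,10E)-13-bromo-2,6,10-trimethyltrideca-2,6,10-triene | CC(C)=CCC/C(C)=C/CC/C(C)=C/CCBr | intermediate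
5 | but-2-ynoic acid | CC#CC(=O)O | starting material
6 | tert-butyl but-2-ynoate | CC#CC(=O)OC(C)(C)C | intermediate
7 | tert-butyl (E)-3-(tributylstannyl)but-2-enoate (Sn trans to the ester) | CCCC[Sn](CCCC)(CCCC)/C(C)=C/C(=O)OC(C)(C)C | intermediate
8 | tert-butyl (2E,6E,10E)-3,7,11,15-tetramethylhexadeca-2,6,10,14-tetraenoate | CC(C)=CCC/C(C)=C/CC/C(C)=C/CC/C(C)=C/C(=O)OC(C)(C)C | intermediate
9 | tert-butyl (2E,6E,10E,14E)-16-hydroxy-3,7,11,15-tetramethylhexadeca-2,6,10,14-tetraenoate | OC/C(C)=C/CC/C(C)=C/CC/C(C)=C/CC/C(C)=C/C(=O)OC(C)(C)C | intermediate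
10 | tert-butyl (2E,6E,10E)-13-[(2R,3R)-3-(hydroxymethyl)-3-methyloxiran-2-yl]-3,7,11-trimethyltrideca-2,6,10-trienoate | OC[C@@]1(C)O[C@@H]1CC/C(C)=C/CC/C(C)=C/CC/C(C)=C/C(=O)OC(C)(C)C | intermediate
11 | TBS ether of 10 | CC(C)(C)[Si](C)(C)OC[C@@]1(C)O[C@@H]1CC/C(C)=C/CC/C(C)=C/CC/C(C)=C/C(=O)OC(C)(C)C | intermediate
12 | 3-O-trimethylsilyl ether of 13 | C=C1CC[C@H]2[C@@](C)(CC[C@@H](O[Si](C)(C)C)[C@]2(C)CO[Si](C)(C)C(C)(C)C)[C@@H]1CC/C(C)=C/C(=O)OC(C)(C)C | intermediate
13 | tert-butyl (13E)-(3R,4S,5S,9R,10S)-18-[(tert-butyldimethylsilyl)oxy]-3-hydroxylabda-8(17),13-dien-15-oate (ent-labdane; 3-OH and C20 cis, CH2OTBS equatorial and trans to C20, trans-decalin, C9 chain cis to C20) | C=C1CC[C@H]2[C@@](C)(CC[C@@H](O)[C@]2(C)CO[Si](C)(C)C(C)(C)C)[C@@H]1CC/C(C)=C/C(=O)OC(C)(C)C | intermediate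
14 | angelic acid, (Z)-2-methylbut-2-enoic acid | C/C=C(/C)C(=O)O | starting material
15 | (Z)-2-methylbut-2-enoic 2,4,6-trichlorobenzoic anhydride | C/C=C(/C)C(=O)OC(=O)c1c(Cl)cc(Cl)cc1Cl | intermediate
16 | tert-butyl (13E)-(3R,4S,5S,9R,10S)-3-[(Z)-2-methylbut-2-enoyloxy]-18-[(tert-butyldimethylsilyl)oxy]labda-8(17),13-dien-15-oate | C=C1CC[C@H]2[C@@](C)(CC[C@@H](OC(=O)/C(C)=C\C)[C@]2(C)CO[Si](C)(C)C(C)(C)C)[C@@H]1CC/C(C)=C/C(=O)OC(C)(C)C | intermediate
17 | trimethylsilyl ester corresponding to 16 (tert-butyl replaced by SiMe3) | C=C1CC[C@H]2[C@@](C)(CC[C@@H](OC(=O)/C(C)=C\C)[C@]2(C)CO[Si](C)(C)C(C)(C)C)[C@@H]1CC/C(C)=C/C(=O)O[Si](C)(C)C | intermediate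
18 | (13E)-(3R,4S,5S,9R,10S)-3-[(Z)-2-methylbut-2-enoyloxy]-18-hydroxylabda-8(17),13-dien-15-oic acid (CNP0420226.2) | C=C1CC[C@H]2[C@@](C)(CC[C@@H](OC(=O)/C(C)=C\C)[C@]2(C)CO)[C@@H]1CC/C(C)=C/C(=O)O | target

## Totals and weak points

Total step count: 10. Longest linear sequence: 8 steps (1, 2, 5, 6, 7, 8, 9, 10) from farnesyl bromide.

Most likely to fail:

Step 5 (alkyl–alkenyl Stille). The homoallylic bromide can eliminate to the conjugated diene (β-hydride loss or fluoride-induced E2). The electron-poor stannane transmetallates slowly, and the E stannane may drift towards the Z isomer. The fallback sets out from 4 and comes back at 8, replacing the vinyl anion by an acetyl anion equivalent. Bromide 4 is alkylated with 2-lithio-2-methyl-1,3-dithiane (n-BuLi, THF, −30 °C) to give 2-methyl-2-[(3E,7E)-4,8,12-trimethyltrideca-3,7,11-trien-1-yl]-1,3-dithiane F1. MeI and CaCO3 in aqueous MeCN unmask (5E,9E)-6,10,14-trimethylpentadeca-5,9,13-trien-2-one F2. Horner–Wadsworth–Emmons olefination with tert-butyl diethylphosphonoacetate and NaH in THF then gives 8, which is separated by chromatography from the minor tert-butyl (2Z,6E,10E)-3,7,11,15-tetramethylhexadeca-2,6,10,14-tetraenoate F3.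

Step 8 (radical bicyclisation). Yields for such cascades are typically modest and the chain can stop at the monocyclic stage. The C4 radical is planar, so the equatorial preference of CH2OTBS is steric only and may be incomplete. The fallback sets out from 11 and comes back at 13 by the cationic manifold: MeAlCl2 in DCM at −78 °C opens the epoxide with anti attack of the alkene at C4. This places the E-derived CH2OTBS group equatorial stereospecifically. The C8 cation loses a proton to give 13 together with its endocyclic isomer, tert-butyl (13E)-(3R,4S,5S,9R,10S)-18-[(tert-butyldimethylsilyl)oxy]-3-hydroxylabda-7,13-dien-15-oate F4, which is removed on AgNO3-impregnated silica.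

Step 9 (angeloylation). The alcohol is flanked by a quaternary carbon, and forcing conditions can isomerise the angelate to the tiglate. The fallback sets out from 13 and comes back at 16 by building the Z alkene on the substrate. DCC/DMAP esterification with 2-[bis(2,2,2-trifluoroethoxy)phosphoryl]propanoic acid gives tert-butyl (13E)-(3R,4S,5S,9R,10S)-3-({2-[bis(2,2,2-trifluoroethoxy)phosphoryl]propanoyl}oxy)-18-[(tert-butyldimethylsilyl)oxy]labda-8(17),13-dien-15-oate F5 (epimer mixture at the phosphonate carbon). Still–Gennari olefination with KN(SiMe3)2, 18-crown-6 and acetaldehyde in THF at −78 °C then gives 16.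

Further compounds
F1 | step 5 | 2-methyl-2-[(3E,7E)-4,8,12-trimethyltrideca-3,7,11-trien-1-yl]-1,3-dithiane | CC(C)=CCC/C(C)=C/CC/C(C)=C/CCC1(C)SCCCS1
F2 | step 5 | (5E,9E)-6,10,14-trimethylpentadeca-5,9,13-trien-2-one | CC(C)=CCC/C(C)=C/CC/C(C)=C/CCC(C)=O
F3 | step 5 | tert-butyl (2Z,6E,10E)-3,7,11,15-tetramethylhexadeca-2,6,10,14-tetraenoate | CC(C)=CCC/C(C)=C/CC/C(C)=C/CC/C(C)=C\C(=O)OC(C)(C)C
F4 | step 8 | tert-butyl (13E)-(3R,4S,5S,9R,10S)-18-[(tert-butyldimethylsilyl)oxy]-3-hydroxylabda-7,13-dien-15-oate | CC1=CC[C@H]2[C@@](C)(CC[C@@H](O)[C@]2(C)CO[Si](C)(C)C(C)(C)C)[C@@H]1CC/C(C)=C/C(=O)OC(C)(C)C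
F5 | step 9 | tert-butyl (13E)-(3R,4S,5S,9R,10S)-3-({2-[bis(2,2,2-trifluoroethoxy)phosphoryl]propanoyl}oxy)-18-[(tert-butyldimethylsilyl)oxy]labda-8(17),13-dien-15-oate | C=C1CC[C@H]2[C@@](C)(CC[C@@H](OC(=O)C(C)P(=O)(OCC(F)(F)F)OCC(F)(F)F)[C@]2(C)CO[Si](C)(C)C(C)(C)C)[C@@H]1CC/C(C)=C/C(=O)OC(C)(C)C
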